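The cyclohexane is closed at the bond between the quaternary ring carbon (the one that carries CH3 and CH2-indol-3-yl) and the neighbouring ring CH that bears the propanoic acid chain. This CH is allylic to the exocyclic isopropylidene group and its chain ends in a carboxyl group, so the chain carboxylate can serve as the allylic leaving group. The precursor is an acyclic α-branched aldehyde that ends in a γ-lactone on a tetrasubstituted alkene. Zerovalent palladium opens the lactone to an η3-allyl complex, the enamine of the aldehyde attacks it, and one operation closes the ring, sets two adjacent stereocentres (one quaternary), places the isopropylidene and frees the acid. The formyl group later becomes the methyl group.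

Key step: step 9

Remark: the aldehyde α-carbon and the lactone carbon are both reset in step 9, so compounds 7, 8 and 13 to 17 are carried as mixtures of epimers at these two carbons; only the methyl-bearing stereocentre from step 2 is kept throughout.

Step 1
Reactants: 1 (E)-but-2-en-1-ol
Product: 2 (E)-but-2-en-1-yl methyl carbonate
Conditions: ClCO2Me, pyridine, CH2Cl2, 0 °C to rt
Reagents that add atoms: methyl chloroformate, COC(=O)Cl
Why: Acylation of the primary allylic alcohol with a chloroformate gives the carbonate leaving group needed for iridium-catalysed allylic substitution; no stereocentre is formed.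

Step 2
Reactants: 2 (E)-but-2-en-1-yl methyl carbonate; 3 dimethyl malonate
Product: 4 dimethyl 2-[(2R)-but-3-en-2-yl]propanedioate
Conditions: [Ir(cod)Cl]2 (2 mol%), O,O'-(1,1'-binaphthalene-2,2'-diyl) N,N-bis(1-phenylethyl)phosphoramidite (4 mol%, the enantiomer that gives the (R) product), TBD (8 mol%), THF, rt
Reagents that add atoms: none
Why: Iridium-catalysed asymmetric allylic alkylation (branched-selective Tsuji–Trost-type substitution) places the malonate on the substituted allyl terminus, and the chiral phosphoramidite–iridium allyl complex sets the methyl-bearing stereocentre as (R) by reagent control.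

Step 3
Reactants: 4 dimethyl 2-[(2R)-but-3-en-2-yl]propanedioate; 5 gramine (3-(dimethylaminomethyl)-1H-indole)
Product: 6 dimethyl 2-[(2R)-but-3-en-2-yl]-2-(1H-indol-3-ylmethyl)propanedioate
Conditions: n-Bu3P (0.3 equiv), MeCN, reflux
Reagents that add atoms: none
Why: Gramine alkylation by elimination–addition (phosphine-promoted loss of dimethylamine, then capture by the malonate anion) installs the indol-3-ylmethyl group without N-protection; the new fully substituted carbon is not stereogenic.

Step 4
Reactants: 6 dimethyl 2-[(2R)-but-3-en-2-yl]-2-(1H-indol-3-ylmethyl)propanedioate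
Product: 7 methyl (3R)-2-(1H-indol-3-ylmethyl)-3-methylpent-4-enoate (both C-2 epimers)
Conditions: LiCl, H2O, DMSO, 160 °C
Reagents that add atoms: none
Why: Krapcho dealkoxycarbonylation removes one ester of the disubstituted malonate by chloride attack on the methyl group and loss of CO2; the new α-stereocentre forms as a mixture, which is harmless because it is reset in step 9.

Step 5
Reactants: 7 methyl (3R)-2-(1H-indol-3-ylmethyl)-3-methylpent-4-enoate
Product: 8 (3R)-2-(1H-indol-3-ylmethyl)-3-methylpent-4-en-1-ol (both C-2 epimers)
Conditions: LiAlH4, THF, 0 °C to rt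
Reagents that add atoms: none
Why: LiAlH4 reduction of the ester gives a primary alcohol that survives hydroboration and cross-coupling and is the latent aldehyde; no stereocentre changes.

Step 6
Reactants: 9 1,1-dibromo-2-methylprop-1-ene; 10 methyl 4-oxobutanoate
Product: 13 5-(1-bromo-2-methylprop-1-en-1-yl)oxolan-2-one (racemic), via lithium carbenoid 11 (not isolated), via lithium alkoxide 12 (not isolated)
Conditions: n-BuLi, THF/Et2O/pentane, −105 °C; then 10, −105 to −20 °C; AcOH
Reagents that add atoms: none
Why: Bromine–lithium exchange gives a 1-bromoalkenyllithium carbenoid that is stable at −105 °C and adds to the aldehyde in preference to the ester, and the γ-alkoxide closes the γ-lactone; the lactone carbon forms racemic, which is harmless because it is ionised in step 9.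

Step 7
Reactants: 8 (3R)-2-(1H-indol-3-ylmethyl)-3-methylpent-4-en-1-ol; 13 5-(1-bromo-2-methylprop-1-en-1-yl)oxolan-2-one
Product: 15 5-[(6R)-7-(hydroxymethyl)-8-(1H-indol-3-yl)-2,6-dimethyloct-2-en-3-yl]oxolan-2-one (mixture of epimers at the lactone carbon and at C-7 of the chain), via alkylborane 14 (not isolated)
Conditions: 9-BBN (2.5 equiv), THF, 0 °C to rt; then 13, Pd(OAc)2 (5 mol%), SPhos (10 mol%), aq. K3PO4, THF, 50 °C; acidic work-up
Reagents that add atoms: none
Why: Anti-Markovnikov hydroboration of the terminal alkene with 9-BBN followed by B-alkyl Suzuki–Miyaura coupling with the alkenyl bromide forms the C(sp3)–C(sp2) bond and the tetrasubstituted alkene, the bulky electron-rich biarylphosphine favouring oxidative addition at C–Br over ionisation of the allylic lactone.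

Step 8
Reactants: 15 5-[(6R)-7-(hydroxymethyl)-8-(1H-indol-3-yl)-2,6-dimethyloct-2-en-3-yl]oxolan-2-one
Product: 16 (3R)-2-(1H-indol-3-ylmethyl)-3,7-dimethyl-6-(5-oxooxolan-2-yl)oct-6-enal (mixture of epimers at C-2 and at the lactone carbon)
Conditions: Dess–Martin periodinane, pyridine, CH2Cl2, 0 °C
Reagents that add atoms: none
Why: Dess–Martin oxidation converts the primary alcohol into the aldehyde under buffered conditions that leave the lactone, the indole N–H and the tetrasubstituted alkene untouched.

Step 9
Reactants: 16 (3R)-2-(1H-indol-3-ylmethyl)-3,7-dimethyl-6-(5-oxooxolan-2-yl)oct-6-enal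
Product: 19 3-[(1R,2S,3R)-2-formyl-2-(1H-indol-3-ylmethyl)-3-methyl-6-(propan-2-ylidene)cyclohexyl]propanoic acid, via imine 17 (not isolated), via cyclised imine 18 (not isolated)
Conditions: Ph2CHNH2 (1.05 equiv), 4 Å MS, toluene, rt; then Pd(PPh3)4 (10 mol%), (PhO)2P(O)OH (5 mol%), 60 °C; then aq. citric acid, THF, rt
Reagents that add atoms: water, O
Why: Zerovalent palladium ionises the allylic C–O bond of the γ-lactone to a cationic η3-allyl palladium complex (termini: the CH that bears the CH2CH2CO2− chain, and the CMe2 carbon) paired with its own tethered carboxylate, while imine 17 tautomerises under acid catalysis to the secondary enamine, which attacks the CH terminus anti to palladium; hydrolysis then returns the aldehyde. The closest known reaction type is the amine/palladium Tsuji–Trost α-allylation of α-branched aldehydes through their enamines, combined with the known use of vinyl lactones as allyl donors whose leaving group stays in the product as a carboxylic acid. The six-membered ring closes by attack of the tethered nucleophile on one terminus of an allyl unit that is tied in through its central carbon (formally 6-endo at the CH=C unit), so the remaining double bond ends exocyclic as the isopropylidene group. The step needs attack at the CH terminus and not at the CMe2 terminus (either would give a six-membered ring), and sterics should secure this because attack at CMe2 would create two adjacent fully substituted carbons. The ring CH stereocentre should follow from a chair transition state with the existing methyl group equatorial and the chain in the syn position of the allyl unit (the anti position clashes with a methyl of the CMe2 terminus), which puts the chain axial and trans to that methyl group; both lactone epimers should converge because the allyl complex can change face by η3–η1–η3 isomerisation at the gem-dimethyl terminus and by reversible lactonisation. The quaternary centre should be set by allylic 1,3-strain and ion pairing: the enamine geometry with nitrogen cis to the methyl-bearing carbon holds that carbon's C–H in the enamine plane and lets the N–H bind the tethered carboxylate, so the formyl carbon ends equatorial, cis to the propanoic acid chain and trans to the secondary methyl group, with the indolylmethyl group axial.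

Step 10
Reactants: 19 3-[(1R,2S,3R)-2-formyl-2-(1H-indol-3-ylmethyl)-3-methyl-6-(propan-2-ylidene)cyclohexyl]propanoic acid
Product: 21 suaveolindole, 3-[(1S,2R,3R)-2-(1H-indol-3-ylmethyl)-2,3-dimethyl-6-(propan-2-ylidene)cyclohexyl]propanoic acid, via hydrazone 20 (not isolated)
Conditions: N2H4·H2O, KOH, diethylene glycol, 130 °C then 200 °C; aq. HCl to pH 3
Reagents that add atoms: none
Why: Wolff–Kishner reduction (Huang–Minlon procedure) turns the non-enolisable neopentyl formyl group into the quaternary methyl group through the hydrazone, with the acid masked as its potassium salt and no stereocentre able to epimerise.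

Compound list
1 | (E)-but-2-en-1-ol | C/C=C/CO | starting material
2 | (E)-but-2-en-1-yl methyl carbonate | C/C=C/COC(=O)OC | intermediate
3 | dimethyl malonate | COC(=O)CC(=O)OC | starting material
4 | dimethyl 2-[(2R)-but-3-en-2-yl]propanedioate | C=C[C@@H](C)C(C(=O)OC)C(=O)OC | intermediate
5 | gramine | CN(C)Cc1c[nH]c2ccccc12 | starting material
6 | dimethyl 2-[(2R)-but-3-en-2-yl]-2-(1H-indol-3-ylmethyl)propanedioate | C=C[C@@H](C)C(Cc1c[nH]c2ccccc12)(C(=O)OC)C(=O)OC | intermediate
7 | methyl (3R)-2-(1H-indol-3-ylmethyl)-3-methylpent-4-enoate, C-2 epimers | C=C[C@@H](C)C(Cc1c[nH]c2ccccc12)C(=O)OC | intermediate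
8 | (3R)-2-(1H-indol-3-ylmethyl)-3-methylpent-4-en-1-ol, C-2 epimers | C=C[C@@H](C)C(CO)Cc1c[nH]c2ccccc12 | intermediate
9 | 1,1-dibromo-2-methylprop-1-ene | CC(C)=C(Br)Br | starting material
10 | methyl 4-oxobutanoate | COC(=O)CCC=O | starting material
11 | 1-bromo-1-lithio-2-methylprop-1-ene | CC(C)=C([Li])Br | intermediate (not isolated)
12 | lithium alkoxide of methyl 5-bromo-4-hydroxy-6-methylhept-5-enoate | COC(=O)CCC(O[Li])C(Br)=C(C)C | intermediate (not isolated)
13 | 5-(1-bromo-2-methylprop-1-en-1-yl)oxolan-2-one, racemic | CC(C)=C(Br)C1CCC(=O)O1 | intermediate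
14 | B-alkyl-9-BBN from 8 (the hydroxyl group also O-borylated) | C1CCC2CCCC1B2CC[C@@H](C)C(COB1C2CCCC1CCC2)Cc1c[nH]c2ccccc12 | intermediate (not isolated)
15 | 5-[(6R)-7-(hydroxymethyl)-8-(1H-indol-3-yl)-2,6-dimethyloct-2-en-3-yl]oxolan-2-one, epimer mixture | CC(C)=C(CC[C@@H](C)C(CO)Cc1c[nH]c2ccccc12)C1CCC(=O)O1 | intermediate
16 | (3R)-2-(1H-indol-3-ylmethyl)-3,7-dimethyl-6-(5-oxooxolan-2-yl)oct-6-enal, epimer mixture | CC(C)=C(CC[C@@H](C)C(C=O)Cc1c[nH]c2ccccc12)C1CCC(=O)O1 | intermediate
17 | N-(diphenylmethyl) aldimine of 16 | CC(C)=C(CC[C@@H](C)C(C=NC(c1ccccc1)c1ccccc1)Cc1c[nH]c2ccccc12)C1CCC(=O)O1 | intermediate (not isolated)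
18 | 3-[(1R,2S,3R)-2-[(diphenylmethylimino)methyl]-2-(1H-indol-3-ylmethyl)-3-methyl-6-(propan-2-ylidene)cyclohexyl]propanoic acid | CC(C)=C1CC[C@@H](C)[C@@](C=NC(c2ccccc2)c2ccccc2)(Cc2c[nH]c3ccccc23)[C@@H]1CCC(=O)O | intermediate (not isolated)
19 | 3-[(1R,2S,3R)-2-formyl-2-(1H-indol-3-ylmethyl)-3-methyl-6-(propan-2-ylidene)cyclohexyl]propanoic acid | CC(C)=C1CC[C@@H](C)[C@@](C=O)(Cc2c[nH]c3ccccc23)[C@@H]1CCC(=O)O | intermediate
20 | hydrazone of 19 | CC(C)=C1CC[C@@H](C)[C@@](C=NN)(Cc2c[nH]c3ccccc23)[C@@H]1CCC(=O)O | intermediate (not isolated)
21 | suaveolindole, 3-[(1S,2R,3R)-2-(1H-indol-3-ylmethyl)-2,3-dimethyl-6-(propan-2-ylidene)cyclohexyl]propanoic acid | CC(C)=C1CC[C@@H](C)[C@@](C)(Cc2c[nH]c3ccccc23)[C@@H]1CCC(=O)O | target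

Total step count: 10. Longest linear sequence: 9 steps (steps 1 to 5 and 7 to 10); step 6 is the side branch.

Steps most likely to fail

Step 9. The lactone may ionise slowly because its alkene is tetrasubstituted, so that β-hydride loss from the allyl complex to a diene competes with ring closure. The enamine may also react through both geometries, giving poor facial selectivity at the quaternary carbon, and the two lactone epimers may not converge fully. The fallback replaces the enamine by an ester enolate, in which both substituents on the enolate carbon are oxygen, so allylic 1,3-strain fixes the face whatever the enolate geometry; it also uses a more easily ionised carbonate. It sets out from ester 7 (with lactone 13 as partner) and comes back at target 21. Lactone 13 is opened with dimethylamine to 5-bromo-4-hydroxy-N,N,6-trimethylhept-5-enamide F1. Ester 7 is hydroborated with 9-BBN to the B-alkyl-9-BBN F2, which is coupled with F1 (Pd(OAc)2, SPhos, aq. K3PO4) to the hydroxy amide ester F3. ClCO2Me and pyridine convert F3 into the allylic methyl carbonate F4. LDA (2.2 equiv, THF, −78 to −20 °C) then forms the indolide/ester enolate, and Pd(PPh3)4 should close the ring to the cyclised ester amide F5, with the ester equatorial, cis to the amide chain and trans to the ring methyl group. LiBH4 reduces the ester to the neopentyl alcohol F6 and Dess–Martin periodinane gives the aldehyde amide F7. The conditions of step 10 then reduce the formyl group through the hydrazone F8 and hydrolyse the amide, giving 21.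

Step 7. Oxidative addition at the hindered C–Br bond may be outrun by ionisation of the allylic lactone C–O bond by zerovalent palladium, or be followed by loss of the β-carboxylate to an allene. The fallback reverses the order of bond formation so that no allylic ester is present during the palladium step. It sets out from alcohol 8 (as its alkylborane 14) and comes back at 15. Alkylborane 14 is coupled once with dibromide 9 under the same palladium conditions to give (3R)-6-bromo-2-(1H-indol-3-ylmethyl)-3,7-dimethyloct-6-en-1-ol F9. A Nozaki–Hiyama–Kishi reaction of F9 with aldehyde 10 (CrCl2, catalytic NiCl2, DMF), which tolerates the free O–H and N–H groups, gives methyl (8R)-4-hydroxy-9-(hydroxymethyl)-10-(1H-indol-3-yl)-8-methyl-5-(propan-2-ylidene)decanoate F10, which lactonises on acidic work-up to 15.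

Step 3. The hindered tertiary malonate anion may add too slowly, so that the reactive indolylmethyl intermediate oligomerises or alkylates at nitrogen. The fallback uses direct SN2 alkylation with an N-protected halide in place of elimination–addition. It sets out from 4 and comes back at 7. Malonate 4 is deprotonated with NaH in DMF and alkylated with tert-butyl 3-(bromomethyl)indole-1-carboxylate to give dimethyl 2-[(2R)-but-3-en-2-yl]-2-[(1-tert-butoxycarbonylindol-3-yl)methyl]propanedioate F11. The Krapcho conditions of step 4 then remove one ester and, thermally, the Boc group, giving 7.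

Further compounds
F1 | step 9 | 5-bromo-4-hydroxy-N,N,6-trimethylhept-5-enamide | CC(C)=C(Br)C(O)CCC(=O)N(C)C
F2 | step 9 | B-alkyl-9-BBN from ester 7 | C1CCC2CCCC1B2CC[C@@H](C)C(Cc1c[nH]c2ccccc12)C(=O)OC
F3 | step 9 | methyl (3R)-6-[4-(dimethylamino)-1-hydroxy-4-oxobutyl]-2-(1H-indol-3-ylmethyl)-3,7-dimethyloct-6-enoate | CC(C)=C(CC[C@@H](C)C(Cc1c[nH]c2ccccc12)C(=O)OC)C(O)CCC(=O)N(C)C
F4 | step 9 | methyl carbonate of F3 | CC(C)=C(CC[C@@H](C)C(Cc1c[nH]c2ccccc12)C(=O)OC)C(OC(=O)OC)CCC(=O)N(C)C
F5 | step 9 | methyl 2-[3-(dimethylamino)-3-oxopropyl]-1-(1H-indol-3-ylmethyl)-6-methyl-3-(propan-2-ylidene)cyclohexane-1-carboxylate | CC(C)=C1CC[C@@H](C)[C@@](C(=O)OC)(Cc2c[nH]c3ccccc23)[C@@H]1CCC(=O)N(C)C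
F6 | step 9 | 3-[2-(hydroxymethyl)-2-(1H-indol-3-ylmethyl)-3-methyl-6-(propan-2-ylidene)cyclohexyl]-N,N-dimethylpropanamide | CC(C)=C1CC[C@@H](C)[C@@](CO)(Cc2c[nH]c3ccccc23)[C@@H]1CCC(=O)N(C)C
F7 | step 9 | 3-[2-formyl-2-(1H-indol-3-ylmethyl)-3-methyl-6-(propan-2-ylidene)cyclohexyl]-N,N-dimethylpropanamide | CC(C)=C1CC[C@@H](C)[C@@](C=O)(Cc2c[nH]c3ccccc23)[C@@H]1CCC(=O)N(C)C
F8 | step 9 | hydrazone of F7 | CC(C)=C1CC[C@@H](C)[C@@](C=NN)(Cc2c[nH]c3ccccc23)[C@@H]1CCC(=O)N(C)C
F9 | step 7 | (3R)-6-bromo-2-(1H-indol-3-ylmethyl)-3,7-dimethyloct-6-en-1-ol | CC(C)=C(Br)CC[C@@H](C)C(CO)Cc1c[nH]c2ccccc12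
F10 | step 7 | methyl (8R)-4-hydroxy-9-(hydroxymethyl)-10-(1H-indol-3-yl)-8-methyl-5-(propan-2-ylidene)decanoate | COC(=O)CCC(O)C(CC[C@@H](C)C(CO)Cc1c[nH]c2ccccc12)=C(C)C
F11 | step 3 | dimethyl 2-[(2R)-but-3-en-2-yl]-2-[(1-tert-butoxycarbonylindol-3-yl)methyl]propanedioate | C=C[C@@H](C)C(Cc1cn(C(=O)OC(C)(C)C)c2ccccc12)(C(=O)OC)C(=O)OC
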